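**Retrosynthetic overview**
- Feature: in the 2,3-dihydrobenzofuran ring, C2 carries ring oxygen O1 and an exocyclic sp2 carbon (C=CH2 in the target, C=O one stage earlier), and C3 is a benzylic carbinol carbon on C3a, ortho to O1. C2–C3 is therefore the bond of an aldol between an aryloxymethyl ketone and an ortho formyl group.
- Late disconnections: the phenol silyl ether; the C3–O angelate (cis alcohol plus angelic acid); the C=CH2 group (from the side-chain ketone by methylenation).
- Key disconnection: C2–C3, back to the open keto aldehyde ArO–CH2–CO–CH2OAc with an ortho CHO group; the proline enamine aldol sets C2 and C3 cis.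
- The keto aldehyde comes from an aryl bromide (CHO by way of a vinyl group) and from O-alkylation of the unchelated hydroxyl of 5'-bromo-2',4'-dihydroxyacetophenone with 1-acetoxy-3-chloropropan-2-one.
- Ring order: the benzene ring is bought; the dihydrofuran ring is the only ring formed, in the key step.

Key step: step 5

Assumption: the sense of induction of (S)-proline is taken from the acid-bridged enamine transition-state model of proline aldol reactions, which leads to the (2S,3R) aldol; should the closure run in the opposite sense, (R)-proline is used and nothing else changes.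

**Route**

Step 1
Reactants: 1 1-(5-bromo-2,4-dihydroxyphenyl)ethan-1-one; 2 3-chloro-2-oxopropyl acetate
Product: 3 3-(4-acetyl-2-bromo-5-hydroxyphenoxy)-2-oxopropyl acetate
Conditions: K2CO3, NaI (cat.), acetone, rt
Reagents that add atoms: none
Why: Williamson ether synthesis in which the 2-hydroxyl is tied up in a hydrogen bond to the acetyl carbonyl and is the weaker acid, so only the 4-hydroxyl should be deprotonated and alkylated, iodide exchange making the α-chloroketone a fast SN2 partner while the acetate survives the anhydrous weak base.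

Step 2
Reactants: 3 3-(4-acetyl-2-bromo-5-hydroxyphenoxy)-2-oxopropyl acetate
Product: 4 3-[4-acetyl-2-bromo-5-(triisopropylsilyloxy)phenoxy]-2-oxopropyl acetate
Conditions: iPr3SiOTf, 2,6-lutidine, CH2Cl2, 0 °C
Reagents that add atoms: triisopropylsilyl trifluoromethanesulfonate, CC(C)[Si](OS(=O)(=O)C(F)(F)F)(C(C)C)C(C)C
Why: O-silylation of the chelated phenol with a silyl triflate and a hindered pyridine base, which should not enolise the side-chain ketone at 0 °C, gives a bulky aryl silyl ether that keeps the phenol out of the acylation in step 9, shields the neighbouring acetyl group in step 7 and can be removed at the end with buffered fluoride.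

Step 3
Reactants: 4 3-[4-acetyl-2-bromo-5-(triisopropylsilyloxy)phenoxy]-2-oxopropyl acetate; 5 tributyl(vinyl)stannane
Product: 6 3-[4-acetyl-2-ethenyl-5-(triisopropylsilyloxy)phenoxy]-2-oxopropyl acetate
Conditions: Pd(PPh3)4 (5 mol %), toluene, 100 °C
Reagents that add atoms: none
Why: Migita–Stille cross-coupling of the aryl bromide runs without base, so the enolisable α-aryloxy ketone, the acetate and the aryl silyl ether should stay untouched while a latent formyl group is put in place.

Step 4
Reactants: 6 3-[4-acetyl-2-ethenyl-5-(triisopropylsilyloxy)phenoxy]-2-oxopropyl acetate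
Product: 8 3-[4-acetyl-2-formyl-5-(triisopropylsilyloxy)phenoxy]-2-oxopropyl acetate, via diol 7 (not isolated)
Conditions: OsO4 (cat.), NaIO4, 2,6-lutidine, 1,4-dioxane/H2O, rt
Reagents that add atoms: osmium tetroxide, O=[Os](=O)(=O)=O; sodium periodate, [Na+].[O-]I(=O)(=O)=O
Why: Lemieux–Johnson oxidation dihydroxylates and cleaves the styrene double bond, the only alkene present, at room temperature in a lutidine-buffered medium, so the aldehyde is revealed without a base strong enough to start a racemic background aldol condensation of the keto aldehyde.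

Step 5
Reactants: 8 3-[4-acetyl-2-formyl-5-(triisopropylsilyloxy)phenoxy]-2-oxopropyl acetate
Product: 11 2-[(2S,3R)-5-acetyl-3-hydroxy-6-(triisopropylsilyloxy)-2,3-dihydro-1-benzofuran-2-yl]-2-oxoethyl acetate, via proline enamine 9 (not isolated), via aldol iminium carboxylate 10 (not isolated)
Conditions: (S)-proline (30 mol %), DMF, 0 °C to rt; work-up with aq. NaH2PO4/Na2HPO4 buffer (pH 7)
Reagents that add atoms: none
Why: (S)-Proline condenses reversibly with the side-chain ketone of 8 on either flank, but only the enamine towards the aryloxy methylene (9) can reach the ortho formyl group, so the bond should form between the aryloxy-bearing carbon and the aldehyde carbon, and hydrolysis of iminium 10 then releases the catalyst. The closest known reaction type is the proline-catalysed intramolecular enolexo aldol reaction of ortho-(2-oxoalkoxy)aryl carbonyl compounds, which gives cis-2-acyl-3-hydroxy-2,3-dihydrobenzofurans. The dihydrofuran ring closes in the 5-enolexo-exo-trig mode, the enamine double bond lying outside the forming ring. C2 is set by attack of the (E)-anti enamine on the face that carries the carboxylic acid, and C3 by the hydrogen bond from that acid to the formyl oxygen, which turns this oxygen towards the enamine nitrogen and so places hydroxyl and acyl group cis; with (S)-proline this model leads to (2S,3R). The step needs site selectivity between the two enamines (secured by a five-membered against a seven-membered closure), cis diastereoselectivity and enantioselectivity (both secured by the acid-bridged transition state), and survival of the β-hydroxy ketone, for which the low temperature, the near-neutral medium and the buffered work-up are chosen, since base or heat would dehydrate it to the aromatic 2-acylbenzofuran.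

Step 6
Reactants: 11 2-[(2S,3R)-5-acetyl-3-hydroxy-6-(triisopropylsilyloxy)-2,3-dihydro-1-benzofuran-2-yl]-2-oxoethyl acetate
Product: 12 2-[(2S,3R)-5-acetyl-3-(triethylsilyloxy)-6-(triisopropylsilyloxy)-2,3-dihydro-1-benzofuran-2-yl]-2-oxoethyl acetate
Conditions: Et3SiOTf, 2,6-lutidine, CH2Cl2, −78 °C
Reagents that add atoms: triethylsilyl trifluoromethanesulfonate, CC[Si](CC)(CC)OS(=O)(=O)C(F)(F)F
Why: O-silylation with a silyl triflate and 2,6-lutidine at −78 °C should neither enolise nor dehydrate a β-hydroxy ketone, and the resulting ether blocks retro-aldol cleavage and E1cB loss of the C3 oxygen while leaving both stereocentres untouched.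

Step 7
Reactants: 12 2-[(2S,3R)-5-acetyl-3-(triethylsilyloxy)-6-(triisopropylsilyloxy)-2,3-dihydro-1-benzofuran-2-yl]-2-oxoethyl acetate
Product: 13 2-[(2R,3R)-5-acetyl-3-(triethylsilyloxy)-6-(triisopropylsilyloxy)-2,3-dihydro-1-benzofuran-2-yl]prop-2-en-1-yl acetate
Conditions: Zn, CH2Br2, TiCl4, THF (reagent pre-formed at −40 °C and aged at 5 °C); then 12, CH2Cl2, 0 °C to rt; aq. NaHCO3 work-up
Reagents that add atoms: dibromomethane, BrCBr
Why: Lombardo methylenation with the non-basic, oxophilic zinc–titanium methylene reagent should convert the inductively activated α,α′-dioxygenated ketone into the 1,1-disubstituted alkene without epimerising C2 or eliminating the β-silyloxy group, leave the acetate ester alone, and, with the reagent kept close to stoichiometric, spare the donor-substituted aryl methyl ketone shielded by the ortho triisopropylsilyloxy group (the C2 descriptor changes from S to R only through the priority change).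

Step 8
Reactants: 13 2-[(2R,3R)-5-acetyl-3-(triethylsilyloxy)-6-(triisopropylsilyloxy)-2,3-dihydro-1-benzofuran-2-yl]prop-2-en-1-yl acetate
Product: 14 2-[(2R,3R)-5-acetyl-3-hydroxy-6-(triisopropylsilyloxy)-2,3-dihydro-1-benzofuran-2-yl]prop-2-en-1-yl acetate
Conditions: HF·pyridine, pyridine, THF, 0 °C
Reagents that add atoms: none
Why: Acid-type desilylation with pyridine-buffered HF·pyridine should cleave the secondary alkyl triethylsilyl ether much faster than the hindered aryl triisopropylsilyl ether, in a medium too weakly acidic to ionise the electron-rich benzylic alcohol.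

Step 9
Reactants: 14 2-[(2R,3R)-5-acetyl-3-hydroxy-6-(triisopropylsilyloxy)-2,3-dihydro-1-benzofuran-2-yl]prop-2-en-1-yl acetate; 15 angelic acid
Product: 17 (2R,3R)-2-(3-acetoxyprop-1-en-2-yl)-5-acetyl-6-(triisopropylsilyloxy)-2,3-dihydro-1-benzofuran-3-yl (Z)-2-methylbut-2-enoate, via mixed anhydride 16 (not isolated)
Conditions: 15, 2,4,6-trichlorobenzoyl chloride, Et3N, toluene, rt; then 14, toluene, 75 °C (no DMAP)
Reagents that add atoms: none
Why: Yamaguchi esterification without a nucleophilic catalyst, in which the alcohol should attack the angeloyl carbonyl of mixed anhydride 16 because the other carbonyl is flanked by two ortho chlorines, the absence of DMAP avoids Z to E isomerisation of the angeloyl unit, the phenol is masked, and C3 keeps its configuration since its C–O bond is not broken.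

Step 10
Reactants: 17 (2R,3R)-2-(3-acetoxyprop-1-en-2-yl)-5-acetyl-6-(triisopropylsilyloxy)-2,3-dihydro-1-benzofuran-3-yl (Z)-2-methylbut-2-enoate
Product: 18 (2R,3R)-2-(3-acetoxyprop-1-en-2-yl)-5-acetyl-6-hydroxy-2,3-dihydro-1-benzofuran-3-yl (Z)-2-methylbut-2-enoate
Conditions: Bu4NF, AcOH, THF, 0 °C
Reagents that add atoms: none
Why: Fluoride-mediated desilylation of an aryl silyl ether is much faster than any attack on the esters, and acetic acid protonates the phenoxide at once, so the acetate, the angelate and the ionisable benzylic ester para to the phenol oxygen should be preserved.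

**Compound list**

1 | 1-(5-bromo-2,4-dihydroxyphenyl)ethan-1-one (5'-bromo-2',4'-dihydroxyacetophenone) | CC(=O)c1cc(Br)c(O)cc1O | starting material
2 | 3-chloro-2-oxopropyl acetate (1-acetoxy-3-chloropropan-2-one) | CC(=O)OCC(=O)CCl | starting material
3 | 3-(4-acetyl-2-bromo-5-hydroxyphenoxy)-2-oxopropyl acetate | CC(=O)OCC(=O)COc1cc(O)c(C(C)=O)cc1Br | intermediate
4 | 3-[4-acetyl-2-bromo-5-(triisopropylsilyloxy)phenoxy]-2-oxopropyl acetate | CC(=O)OCC(=O)COc1cc(O[Si](C(C)C)(C(C)C)C(C)C)c(C(C)=O)cc1Br | intermediate
5 | tributyl(vinyl)stannane | C=C[Sn](CCCC)(CCCC)CCCC | starting material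
6 | 3-[4-acetyl-2-ethenyl-5-(triisopropylsilyloxy)phenoxy]-2-oxopropyl acetate | CC(=O)OCC(=O)COc1cc(O[Si](C(C)C)(C(C)C)C(C)C)c(C(C)=O)cc1C=C | intermediate
7 | 3-[4-acetyl-2-(1,2-dihydroxyethyl)-5-(triisopropylsilyloxy)phenoxy]-2-oxopropyl acetate (racemic diol formed in the flask) | CC(=O)OCC(=O)COc1cc(O[Si](C(C)C)(C(C)C)C(C)C)c(C(C)=O)cc1C(O)CO | intermediate
8 | 3-[4-acetyl-2-formyl-5-(triisopropylsilyloxy)phenoxy]-2-oxopropyl acetate (key-step precursor) | CC(=O)OCC(=O)COc1cc(O[Si](C(C)C)(C(C)C)C(C)C)c(C(C)=O)cc1C=O | intermediate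
9 | (E)-enamine of 8 with (S)-proline on the aryloxy flank (formed in the flask) | CC(=O)OC/C(=C\Oc1cc(O[Si](C(C)C)(C(C)C)C(C)C)c(C(C)=O)cc1C=O)N1CCC[C@H]1C(=O)O | intermediate
10 | iminium carboxylate of the cyclised (2S,3R) aldol with (S)-proline (formed in the flask) | CC(=O)OCC(=[N+]1CCC[C@H]1C(=O)[O-])[C@H]1Oc2cc(O[Si](C(C)C)(C(C)C)C(C)C)c(C(C)=O)cc2[C@H]1O | intermediate
11 | 2-[(2S,3R)-5-acetyl-3-hydroxy-6-(triisopropylsilyloxy)-2,3-dihydro-1-benzofuran-2-yl]-2-oxoethyl acetate (key-step product) | CC(=O)OCC(=O)[C@H]1Oc2cc(O[Si](C(C)C)(C(C)C)C(C)C)c(C(C)=O)cc2[C@H]1O | intermediate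
12 | 2-[(2S,3R)-5-acetyl-3-(triethylsilyloxy)-6-(triisopropylsilyloxy)-2,3-dihydro-1-benzofuran-2-yl]-2-oxoethyl acetate | CC(=O)OCC(=O)[C@H]1Oc2cc(O[Si](C(C)C)(C(C)C)C(C)C)c(C(C)=O)cc2[C@H]1O[Si](CC)(CC)CC | intermediate
13 | 2-[(2R,3R)-5-acetyl-3-(triethylsilyloxy)-6-(triisopropylsilyloxy)-2,3-dihydro-1-benzofuran-2-yl]prop-2-en-1-yl acetate | C=C(COC(C)=O)[C@H]1Oc2cc(O[Si](C(C)C)(C(C)C)C(C)C)c(C(C)=O)cc2[C@H]1O[Si](CC)(CC)CC | intermediate
14 | 2-[(2R,3R)-5-acetyl-3-hydroxy-6-(triisopropylsilyloxy)-2,3-dihydro-1-benzofuran-2-yl]prop-2-en-1-yl acetate | C=C(COC(C)=O)[C@H]1Oc2cc(O[Si](C(C)C)(C(C)C)C(C)C)c(C(C)=O)cc2[C@H]1O | intermediate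
15 | angelic acid, (Z)-2-methylbut-2-enoic acid | C/C=C(/C)C(=O)O | starting material
16 | (Z)-2-methylbut-2-enoic 2,4,6-trichlorobenzoic anhydride (formed in the flask) | C/C=C(/C)C(=O)OC(=O)c1c(Cl)cc(Cl)cc1Cl | intermediate
17 | (2R,3R)-2-(3-acetoxyprop-1-en-2-yl)-5-acetyl-6-(triisopropylsilyloxy)-2,3-dihydro-1-benzofuran-3-yl (Z)-2-methylbut-2-enoate | C=C(COC(C)=O)[C@H]1Oc2cc(O[Si](C(C)C)(C(C)C)C(C)C)c(C(C)=O)cc2[C@H]1OC(=O)/C(C)=C\C | intermediate
18 | (2R,3R)-2-(3-acetoxyprop-1-en-2-yl)-5-acetyl-6-hydroxy-2,3-dihydro-1-benzofuran-3-yl (Z)-2-methylbut-2-enoate (CNP0323250.1) | C=C(COC(C)=O)[C@H]1Oc2cc(O)c(C(C)=O)cc2[C@H]1OC(=O)/C(C)=C\C | target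

**Step count**

Total steps: 10. Longest linear sequence: 10 steps (1 to 18); 2, 5 and 15 enter as single building blocks.

**Steps most likely to fail**

Step 5 (key aldol). What may go wrong: incomplete facial control at the electron-rich formyl group, or erosion of enantiomeric purity by retro-aldol opening and re-closure; dehydration of the β-hydroxy ketone is held back only by the mild conditions. Fallback (resolution in place of catalyst control): setting out from 8, the closure is run with racemic proline under the same conditions. This should keep the cis relationship and give 11 together with its enantiomer 2-[(2R,3S)-5-acetyl-3-hydroxy-6-(triisopropylsilyloxy)-2,3-dihydro-1-benzofuran-2-yl]-2-oxoethyl acetate F1. Silylation as in step 6 should then give 12 together with its enantiomer 2-[(2R,3S)-5-acetyl-3-(triethylsilyloxy)-6-(triisopropylsilyloxy)-2,3-dihydro-1-benzofuran-2-yl]-2-oxoethyl acetate F2. Preparative chromatography on a chiral stationary phase (amylose tris(3,5-dimethylphenylcarbamate) on silica) separates the two silyl ethers, and the route is rejoined at 12.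

Step 7 (methylenation). What may go wrong: competing methylenation of the aryl acetyl group, Lewis-acid-induced ionisation of the benzylic silyloxy group with aromatisation to the benzofuran, or reductive loss of the α-acetoxy group by zinc. Fallback (two-step Peterson olefination in place of the titanium methylene reagent): setting out from 12, the weakly basic organocerium reagent made from Me3SiCH2MgCl and CeCl3 (THF, −78 °C) is added. It should pick the inductively activated, chelating side-chain ketone over the hindered, donor-substituted aryl ketone and the ester, and give the β-hydroxysilane 2-[(2S,3R)-5-acetyl-3-(triethylsilyloxy)-6-(triisopropylsilyloxy)-2,3-dihydro-1-benzofuran-2-yl]-2-hydroxy-3-(trimethylsilyl)propyl acetate F3 as a mixture of carbinol epimers. HF·pyridine in THF should then bring about the acid-type Peterson elimination and the loss of the triethylsilyl group in one operation, and the route is rejoined at 14.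

Step 9 (angelate). What may go wrong: isomerisation of the angeloyl unit to the tigloyl (E) unit in the activated acyl species, and slow acylation of the hindered benzylic hydroxyl cis to the C2 substituent, with elimination competing on prolonged heating. Fallback (build the Z double bond on the ester instead of bringing it in): setting out from 14, Steglich esterification (DCC, DMAP, CH2Cl2) with 2-[bis(2,2,2-trifluoroethoxy)phosphoryl]propanoic acid, an acid with no double bond to isomerise, gives (2R,3R)-2-(3-acetoxyprop-1-en-2-yl)-5-acetyl-6-(triisopropylsilyloxy)-2,3-dihydro-1-benzofuran-3-yl 2-[bis(2,2,2-trifluoroethoxy)phosphoryl]propanoate F4. Still–Gennari olefination (KN(SiMe3)2, 18-crown-6, THF, −78 °C, then acetaldehyde) should form the Z-configured 2-methylbut-2-enoate, and the route is rejoined at 17.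

**Further compounds**

F1 | step 5 | 2-[(2R,3S)-5-acetyl-3-hydroxy-6-(triisopropylsilyloxy)-2,3-dihydro-1-benzofuran-2-yl]-2-oxoethyl acetate | CC(=O)OCC(=O)[C@@H]1Oc2cc(O[Si](C(C)C)(C(C)C)C(C)C)c(C(C)=O)cc2[C@@H]1O
F2 | step 5 | 2-[(2R,3S)-5-acetyl-3-(triethylsilyloxy)-6-(triisopropylsilyloxy)-2,3-dihydro-1-benzofuran-2-yl]-2-oxoethyl acetate | CC(=O)OCC(=O)[C@@H]1Oc2cc(O[Si](C(C)C)(C(C)C)C(C)C)c(C(C)=O)cc2[C@@H]1O[Si](CC)(CC)CC
F3 | step 7 | 2-[(2S,3R)-5-acetyl-3-(triethylsilyloxy)-6-(triisopropylsilyloxy)-2,3-dihydro-1-benzofuran-2-yl]-2-hydroxy-3-(trimethylsilyl)propyl acetate | CC(=O)OCC(O)(C[Si](C)(C)C)[C@H]1Oc2cc(O[Si](C(C)C)(C(C)C)C(C)C)c(C(C)=O)cc2[C@H]1O[Si](CC)(CC)CC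
F4 | step 9 | (2R,3R)-2-(3-acetoxyprop-1-en-2-yl)-5-acetyl-6-(triisopropylsilyloxy)-2,3-dihydro-1-benzofuran-3-yl 2-[bis(2,2,2-trifluoroethoxy)phosphoryl]propanoate | C=C(COC(C)=O)[C@H]1Oc2cc(O[Si](C(C)C)(C(C)C)C(C)C)c(C(C)=O)cc2[C@H]1OC(=O)C(C)P(=O)(OCC(F)(F)F)OCC(F)(F)F
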